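In a one-step world free monomer adds to the ends that initiator begins, one chain per initiator, until none is free, and the average length n, monomer in chains over chains begun, reaches the ceiling C = 19.3, free monomer charged per initiator charged.

the same everywhere: free monomer 27 mM; initiator 1.4 mM

|  | transfer agent | protic impurity | remark | time |
|---|---|---|---|---|
| summer | 8.1 mM | 0.13 mM | run made earlier |  |
| dusk | 8.1 mM | 0.41 mM | run made earlier |  |
| Tuesday's | 8.10 mM | 0.540 mM |  | 10 d |
| Friday's | 8.10 mM | 0.150 mM |  | 10 d |

| run | time / d | monomer in chains / % |
|---|---|---|
| summer | 0.625 | 22 |
| summer | 1.67 | 35 |
| summer | 3.00 | 50 |
| summer | 5.00 | 57 |
| dusk | 0.417 | 10 |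
| dusk | 0.833 | 22 |
| dusk | 2.00 | 41 |
| dusk | 5.00 | 56 |

(scatter of a reading: 2 percentage points)

- the average divides the monomer in chains by the number of chains begun, living and dead together
- the numbers in the tables scatter with a standard deviation of 2 percentage points
- the earlier runs do not show the number of chains; that part of a forecast is a guess

- which of the two ends with the longer chains by the average number of monomer units in a chain (chains begun, living or dead) ("neither" if they lie within 10%) (Tuesday's / Friday's / neither)
- average number of monomer units in a chain (chains begun, living or dead) at the end, Tuesday's
- average number of monomer units in a chain (chains begun, living or dead) at the end, Friday's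

C is my bound from above. With f the share of charged free monomer in chains, n = fC while chains begun equal the initiator charged. My first bound from below lets every transfer agent begin a chain as well, and the summer reading of 57% at 5.00 d then gives 1.62. I tighten this from the curves: both flatten with free monomer left, which I read as ends dying, so I take the agent to end chains without beginning any. That is my guess; no reading counts chains. With f taken no lower than that summer reading, my bracket then runs from 11.0 to C. The dusk run, with 3.15 times the protic impurity of the summer run, reads 56% at that time against 57%, a gap within the scatter of 2 percentage points, so I expect nearly equal f in Tuesday's and Friday's, and the answer neither.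

The forecast differs from my reckoning: it says Tuesday's, with 4.2 for Tuesday's and 3.1 for Friday's, and its ground is “Chain count depends on transfer, which the data do not show”. Both values lie above 1.62 but below my tightened bracket.

The flask gives neither: 12.3 for Tuesday's and 12.5 for Friday's.

    living end + transfer agent → dead chain (kL = 4.60 × 10⁻⁴ /M/s)
    protic impurity + free monomer → quenched substrate (k = 0.0350 /M/s)
    free monomer + initiator → living end + monomer in chains (k = 0.00420 /M/s)
    free monomer + living end → monomer in chains + living end, rate k4*[living end]*[free monomer] (k = 0.00260 /M/s)

In Tuesday's the living end has a pseudo-first-order half-life of 2.2 d against transfer agent at the charged concentrations, shorter than the 3.5 d half-life of free monomer by its turning into monomer in chains at 1.63 d, and at 10.0 d that flask holds 0.0842 mM of living end and 1.32 mM of dead chain, together 1.40 mM, with 34% of its free monomer left. So fC reads 12.3 for Tuesday's and 12.5 for Friday's, and for the neighbouring flask, Tuesday's charged with 68 mM of free monomer, where f is 63.6%, fC with that flask's own C is 30.9, and that flask's average is 30.9.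

The readings were computed with constants of no real substance, and the scatter is random.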